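A leftover is where we start: once the first exchange has taken its share, summer's charge still leaves 1.00 equiv of incoming ligand per starting complex, and we reckon the second exchange on that.

| flask | starting complex | incoming ligand | remark | time |
|---|---|---|---|---|
| Wednesday's | 0.026 M | 0.63 equiv | run made earlier |  |
| summer | 0.026 M | 2.00 equiv |  | 4.0 d |
| dawn | 0.026 M | 3.00 equiv |  | 4.0 d |
| winter | 0.026 M | 1.00 equiv |  | 4.0 d |

Wednesday's run (percent of the starting complex charged)

| time / h | complex with one exchanged / % | complex with two exchanged / % |
|---|---|---|
| 2.50 | 12.8 | 0 |
| 8.00 | 30.6 | 0.9 |
| 15.0 | 40.6 | 0 |
| 20.0 | 47.2 | 1.2 |
| 30.0 | 51.0 | 0.7 |
| 40.0 | 53.0 | 1.4 |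
| 50.0 | 55.9 | 1.8 |

(standard deviation of a reading: 1 percentage point)

- a reading or a percentage of complex with two exchanged counts all its forms, free or not
- no earlier run changes the charge of incoming ligand; that part of a forecast is a guess

- which of these holds the largest part of the starting complex at the end of summer (complex with two exchanged / starting complex / complex with one exchanged)
- which of these holds the largest part of the starting complex at the end of dawn (complex with two exchanged / starting complex / complex with one exchanged)
- which of these holds the largest part of the starting complex at the end of winter (complex with two exchanged / starting complex / complex with one exchanged)
- final complex with one exchanged in summer, as a percentage of the starting complex charged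

Wednesday's first reading gives the first step a pace of 0.0813 h⁻¹ per equivalent of ligand. The second step barely clears the scatter, so we use a relation without time. The steps share the ligand in the proportion [starting complex] to s[complex with one exchanged], s being the selectivity factor. With y the fraction of one-exchanged and m that of starting complex, taken as what y leaves, two-exchanged should for small s read s(−ln m − y). The last three readings sum to 3.90 %, which gives s = 0.0567, uncertain by 44.4 %. Multiplying gives K = 0.00461 h⁻¹, the second-exchange pace per equivalent of free ligand at this concentration.

In summer the first step's starting half-life, by our reckoning 4.26 h, is far shorter than the 4.0 d run, so we take that step as settled. Two ways follow. Holding the leftover constant (pseudo-first-order) gives 64.2 % one-exchanged. Balancing it instead, each second exchange spends one ligand and one one-exchanged, so summer's free ligand tracks the one-exchanged fraction, which becomes 1/(1+Kt) = 69.3 %. The first way cheats: by its own end 35.8 % of that ligand is spent, yet it still counts it. We commit to the balance. Dawn's leftover is twice summer's, and the same balance gives 47.3 % one-exchanged, narrowly favouring two-exchanged. Winter's charge leaves 0 equiv over the first exchange, and with s this small we expect one-exchanged largest there.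

The forecast, reading “simple stepwise substitution”, chose complex with one exchanged for summer, complex with two exchanged for dawn and complex with one exchanged for winter, with 68 % one-exchanged in summer against our 69.3 %.

Summer ends with 69.2 % one-exchanged, and complex with one exchanged is the largest part.

    starting complex + incoming ligand → leaving ligand + complex with one exchanged (k = 0.0653 L mol⁻¹ min⁻¹)
    complex with one exchanged + incoming ligand → leaving ligand + complex with two exchanged (k = 0.00307 L mol⁻¹ min⁻¹)
    crystals ⇌ complex with two exchanged, rate k3*(cs3 - [complex with two exchanged]) while solid is left; crystals form when [complex with two exchanged] > cs3 (solubility = 6.60 mM, k = 0.00310 min⁻¹)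

Crystals hold 4.15 % of summer's charge at its end, yet they leave the one-exchanged amount unmoved. In summer at 40.0 d, with crystals at 56.6 %, K gives 18.4 % one-exchanged, and the flask stands at 17.9 %.

Take a neighbour of summer with 0.044 M starting complex and the same equivalents: taking the pace as proportional to concentration, K grows by a factor of 1.69, which gives 57.2 % one-exchanged. That flask's computed result is 56.7 %.

The numbers in the tables were computed for substances that don't exist.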